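**Retrosynthetic overview**
1. Target 17 ⇒ global desilylation and aldehyde reduction back to aryl ester 15. Its ArO–C(=O) bond is cut into salicylaldehyde 10 and the protected orsellinoyl chloride 14.
2. The CHO in 10 is the latent second CH2OH. By hydrogen-bonding its ortho phenol, it leaves only the para phenol free for acylation.
3. 10 ⇒ ortho-formylation of the symmetric 2-prenylresorcinol 8 ⇒ directed ortho-metalation/prenylation of bis-MOM, O-TBDPS 3,5-dihydroxybenzyl alcohol.
4. No ring is formed: both benzene rings are bought (3,5-dihydroxybenzyl alcohol and orsellinic acid).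

Assumption: the target has no stereocentre and no stereogenic alkene, so "single enantiomer" needs no stereocontrol. Purchased building blocks whose atoms stay in the target (1, 4, 9, 11) are numbered and repeated on the reagent line where they act as reagents; protecting-group reagents appear on the reagent line only.

**Step 1**
Reactants: 1 3,5-dihydroxybenzyl alcohol
Product: 2 [3,5-bis(methoxymethoxy)phenyl]methanol
Conditions: MOMCl (2.1 equiv), K2CO3, acetone, 0 °C → rt
Reagents that add atoms: chloromethyl methyl ether, COCCl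
Why: Carbonate deprotonates only the phenols (pKa about 10 versus about 15 for the benzylic OH), so the Williamson-type O-alkylation is chemoselective for the two ArOH groups.

**Step 2**
Reactants: 2 [3,5-bis(methoxymethoxy)phenyl]methanol
Product: 3 tert-butyl{[3,5-bis(methoxymethoxy)benzyl]oxy}diphenylsilane
Conditions: TBDPSCl, imidazole, DMF, rt
Reagents that add atoms: tert-butyldiphenylsilyl chloride, CC(C)(C)[Si](Cl)(c1ccccc1)c1ccccc1
Why: Standard silylation of a primary alcohol; TBDPS is chosen because it tolerates n-BuLi and the later acidic MOM removal and leaves with the TBS groups at the end.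

**Step 3**
Reactants: 3 tert-butyl{[3,5-bis(methoxymethoxy)benzyl]oxy}diphenylsilane, 4 prenyl bromide (1-bromo-3-methylbut-2-ene)
Product: 7 tert-butyl{[3,5-bis(methoxymethoxy)-4-(3-methylbut-2-en-1-yl)benzyl]oxy}diphenylsilane, via aryllithium 5 (not isolated), via arylcopper 6 (not isolated)
Conditions: n-BuLi, THF, 0 °C; CuI (1.3 equiv), −20 °C; prenyl bromide, −20 °C → rt
Reagents that add atoms: prenyl bromide 4, CC(C)=CCBr
Why: Directed ortho-metalation occurs at the position flanked by both OMOM groups, and Li→Cu transmetalation gives clean SN2 (α) allylation by prenyl bromide.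

**Step 4**
Reactants: 7 tert-butyl{[3,5-bis(methoxymethoxy)-4-(3-methylbut-2-en-1-yl)benzyl]oxy}diphenylsilane
Product: 8 5-{[(tert-butyldiphenylsilyl)oxy]methyl}-2-(3-methylbut-2-en-1-yl)benzene-1,3-diol
Conditions: p-TsOH·H2O (cat.), MeOH, rt
Reagents that add atoms: none
Why: Acid-catalysed transacetalisation removes aryl MOM ethers under conditions mild enough to spare the primary TBDPS ether and the prenyl alkene (no chroman formation at rt).

**Step 5**
Reactants: 8 5-{[(tert-butyldiphenylsilyl)oxy]methyl}-2-(3-methylbut-2-en-1-yl)benzene-1,3-diol, 9 paraformaldehyde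
Product: 10 6-{[(tert-butyldiphenylsilyl)oxy]methyl}-2,4-dihydroxy-3-(3-methylbut-2-en-1-yl)benzaldehyde
Conditions: MgCl2, Et3N, (CH2O)n, MeCN, reflux
Reagents that add atoms: paraformaldehyde 9, C=O
Why: Casnati–Skattebøl magnesium-phenoxide ortho-formylation; the two open ring positions of symmetric 8 are equivalent, so one mono-aldehyde results, with a second formaldehyde acting as hydride acceptor.

**Step 6**
Reactants: 11 orsellinic acid (2,4-dihydroxy-6-methylbenzoic acid)
Product: 13 2,4-bis[(tert-butyldimethylsilyl)oxy]-6-methylbenzoic acid, via tris-TBS silyl ester 12 (not isolated)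
Conditions: TBSCl (3.5 equiv), imidazole, DMF, rt; then AcOH/THF/H2O, rt
Reagents that add atoms: tert-butyldimethylsilyl chloride, CC(C)(C)[Si](C)(C)Cl
Why: Exhaustive silylation followed by selective hydrolysis of the much more labile silyl ester leaves the two aryl silyl ethers and the free acid.

**Step 7**
Reactants: 13 2,4-bis[(tert-butyldimethylsilyl)oxy]-6-methylbenzoic acid, 10 6-{[(tert-butyldiphenylsilyl)oxy]methyl}-2,4-dihydroxy-3-(3-methylbut-2-en-1-yl)benzaldehyde
Product: 15 5-{[(tert-butyldiphenylsilyl)oxy]methyl}-4-formyl-3-hydroxy-2-(3-methylbut-2-en-1-yl)phenyl 2,4-bis[(tert-butyldimethylsilyl)oxy]-6-methylbenzoate, via acid chloride 14 (not isolated)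
Conditions: (COCOCl)2-free wording: (COCl)2, DMF (cat.), CH2Cl2, 0 °C → rt, evaporate; then 10, Et3N, DMAP (cat.), CH2Cl2, 0 °C → rt
Reagents that add atoms: none
Why: Acid chloride formation and DMAP-catalysed O-acylation; the 4-OH para to CHO is the acidic, non-chelated phenol, while the 2-OH is hydrogen-bonded to the aldehyde and flanked by two ortho groups.

**Step 8**
Reactants: 15 5-{[(tert-butyldiphenylsilyl)oxy]methyl}-4-formyl-3-hydroxy-2-(3-methylbut-2-en-1-yl)phenyl 2,4-bis[(tert-butyldimethylsilyl)oxy]-6-methylbenzoate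
Product: 16 5-{[(tert-butyldiphenylsilyl)oxy]methyl}-3-hydroxy-4-(hydroxymethyl)-2-(3-methylbut-2-en-1-yl)phenyl 2,4-bis[(tert-butyldimethylsilyl)oxy]-6-methylbenzoate
Conditions: NaBH4, THF/MeOH, −10 → 0 °C; aq. NH4Cl
Reagents that add atoms: none
Why: Chemoselective borohydride reduction of the aldehyde; the 2,6-disubstituted (mesitoate-like) aryl ester and the silyl ethers are inert at low temperature and short reaction time.

**Step 9**
Reactants: 16 5-{[(tert-butyldiphenylsilyl)oxy]methyl}-3-hydroxy-4-(hydroxymethyl)-2-(3-methylbut-2-en-1-yl)phenyl 2,4-bis[(tert-butyldimethylsilyl)oxy]-6-methylbenzoate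
Product: 17 3-hydroxy-4,5-bis(hydroxymethyl)-2-(3-methylbut-2-en-1-yl)phenyl 2,4-dihydroxy-6-methylbenzoate (target)
Conditions: HF·pyridine, pyridine, THF, 0 °C → rt
Reagents that add atoms: none
Why: Fluoride-driven global desilylation under buffered, non-basic conditions removes both aryl TBS ethers and the TBDPS ether without touching the aryl ester, the prenyl alkene or the o-hydroxybenzyl alcohol.

**Compound list**
1 | 3,5-dihydroxybenzyl alcohol | OCc1cc(O)cc(O)c1 | starting material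
2 | [3,5-bis(methoxymethoxy)phenyl]methanol | COCOc1cc(CO)cc(OCOC)c1 | intermediate
3 | tert-butyl{[3,5-bis(methoxymethoxy)benzyl]oxy}diphenylsilane | COCOc1cc(CO[Si](c2ccccc2)(c2ccccc2)C(C)(C)C)cc(OCOC)c1 | intermediate
4 | prenyl bromide (1-bromo-3-methylbut-2-ene) | CC(C)=CCBr | starting material
5 | aryllithium: {4-[(TBDPS-oxy)methyl]-2,6-bis(methoxymethoxy)phenyl}lithium | COCOc1cc(CO[Si](c2ccccc2)(c2ccccc2)C(C)(C)C)cc(OCOC)c1[Li] | intermediate
6 | arylcopper: {4-[(TBDPS-oxy)methyl]-2,6-bis(methoxymethoxy)phenyl}copper(I) | COCOc1cc(CO[Si](c2ccccc2)(c2ccccc2)C(C)(C)C)cc(OCOC)c1[Cu] | intermediate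
7 | tert-butyl{[3,5-bis(methoxymethoxy)-4-(3-methylbut-2-en-1-yl)benzyl]oxy}diphenylsilane | COCOc1cc(CO[Si](c2ccccc2)(c2ccccc2)C(C)(C)C)cc(OCOC)c1CC=C(C)C | intermediate
8 | 5-{[(tert-butyldiphenylsilyl)oxy]methyl}-2-(3-methylbut-2-en-1-yl)benzene-1,3-diol | CC(C)=CCc1c(O)cc(CO[Si](c2ccccc2)(c2ccccc2)C(C)(C)C)cc1O | intermediate
9 | paraformaldehyde (formaldehyde source) | C=O | starting material
10 | 6-{[(tert-butyldiphenylsilyl)oxy]methyl}-2,4-dihydroxy-3-(3-methylbut-2-en-1-yl)benzaldehyde | CC(C)=CCc1c(O)cc(CO[Si](c2ccccc2)(c2ccccc2)C(C)(C)C)c(C=O)c1O | intermediate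
11 | orsellinic acid (2,4-dihydroxy-6-methylbenzoic acid) | Cc1cc(O)cc(O)c1C(=O)O | starting material
12 | tert-butyldimethylsilyl 2,4-bis[(tert-butyldimethylsilyl)oxy]-6-methylbenzoate | Cc1cc(O[Si](C)(C)C(C)(C)C)cc(O[Si](C)(C)C(C)(C)C)c1C(=O)O[Si](C)(C)C(C)(C)C | intermediate
13 | 2,4-bis[(tert-butyldimethylsilyl)oxy]-6-methylbenzoic acid | Cc1cc(O[Si](C)(C)C(C)(C)C)cc(O[Si](C)(C)C(C)(C)C)c1C(=O)O | intermediate
14 | 2,4-bis[(tert-butyldimethylsilyl)oxy]-6-methylbenzoyl chloride | Cc1cc(O[Si](C)(C)C(C)(C)C)cc(O[Si](C)(C)C(C)(C)C)c1C(=O)Cl | intermediate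
15 | 5-{[(tert-butyldiphenylsilyl)oxy]methyl}-4-formyl-3-hydroxy-2-(3-methylbut-2-en-1-yl)phenyl 2,4-bis[(tert-butyldimethylsilyl)oxy]-6-methylbenzoate | CC(C)=CCc1c(OC(=O)c2c(C)cc(O[Si](C)(C)C(C)(C)C)cc2O[Si](C)(C)C(C)(C)C)cc(CO[Si](c2ccccc2)(c2ccccc2)C(C)(C)C)c(C=O)c1O | intermediate
16 | 5-{[(tert-butyldiphenylsilyl)oxy]methyl}-3-hydroxy-4-(hydroxymethyl)-2-(3-methylbut-2-en-1-yl)phenyl 2,4-bis[(tert-butyldimethylsilyl)oxy]-6-methylbenzoate | CC(C)=CCc1c(OC(=O)c2c(C)cc(O[Si](C)(C)C(C)(C)C)cc2O[Si](C)(C)C(C)(C)C)cc(CO[Si](c2ccccc2)(c2ccccc2)C(C)(C)C)c(CO)c1O | intermediate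
17 | 3-hydroxy-4,5-bis(hydroxymethyl)-2-(3-methylbut-2-en-1-yl)phenyl 2,4-dihydroxy-6-methylbenzoate | CC(C)=CCc1c(OC(=O)c2c(C)cc(O)cc2O)cc(CO)c(CO)c1O | target

**Step count**
Total steps: 9. Longest linear sequence: 8 (steps 1, 2, 3, 4, 5, 7, 8, 9).

**Three steps most likely to fail**

Step 5 (formylation next to the bulky CH2OTBDPS group; risk of stalling or double formylation). The fallback sets out from 7 and comes back at 10. A second directed ortho-lithiation of 7 (s-BuLi/TMEDA, THF, −78 °C) at the position between OMOM and CH2OTBDPS, quenched with DMF, gives 6-{[(tert-butyldiphenylsilyl)oxy]methyl}-2,4-bis(methoxymethoxy)-3-(3-methylbut-2-en-1-yl)benzaldehyde F1. Removing both MOM ethers with catalytic TsOH in MeOH then gives 10.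

Step 7 (hindered 2,6-disubstituted acid chloride reacting with a weakly nucleophilic, formyl-conjugated phenol). The fallback sets out from 8 (with 14 made as in step 7) and comes back at 15, reversing the order of acylation and formylation. Because 8 is symmetric, mono-acylation of its electron-rich phenol with one equivalent of 14 (Et3N, cat. DMAP, −20 °C) gives 5-{[(tert-butyldiphenylsilyl)oxy]methyl}-3-hydroxy-2-(3-methylbut-2-en-1-yl)phenyl 2,4-bis[(tert-butyldimethylsilyl)oxy]-6-methylbenzoate F2. Magnesium-mediated ortho-formylation of the remaining phenol, whose only free ortho position lies next to CH2OTBDPS, then gives 15.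

Step 9 (slow TBDPS cleavage in a product with a labile aryl ester, an o-prenylphenol and an o-hydroxybenzyl alcohol). The fallback sets out from 10 and comes back at 17, removing the robust silyl group before the ester exists. TBAF in THF at 0 °C converts 10 into 2,4-dihydroxy-6-(hydroxymethyl)-3-(3-methylbut-2-en-1-yl)benzaldehyde F3, which may sit partly as its lactol. Acylation of its acidic 4-phenoxide with 14 (K2CO3, acetone, 0 °C, no DMAP, so the neutral primary alcohol is spared) gives 4-formyl-3-hydroxy-5-(hydroxymethyl)-2-(3-methylbut-2-en-1-yl)phenyl 2,4-bis[(tert-butyldimethylsilyl)oxy]-6-methylbenzoate F4. NaBH4 reduction gives 3-hydroxy-4,5-bis(hydroxymethyl)-2-(3-methylbut-2-en-1-yl)phenyl 2,4-bis[(tert-butyldimethylsilyl)oxy]-6-methylbenzoate F5. Its two aryl TBS ethers come off within minutes with TBAF/AcOH at 0 °C to give 17.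

**Further compounds**
F1 | step 5 | 6-{[(tert-butyldiphenylsilyl)oxy]methyl}-2,4-bis(methoxymethoxy)-3-(3-methylbut-2-en-1-yl)benzaldehyde | COCOc1cc(CO[Si](c2ccccc2)(c2ccccc2)C(C)(C)C)c(C=O)c(OCOC)c1CC=C(C)C
F2 | step 7 | 5-{[(tert-butyldiphenylsilyl)oxy]methyl}-3-hydroxy-2-(3-methylbut-2-en-1-yl)phenyl 2,4-bis[(tert-butyldimethylsilyl)oxy]-6-methylbenzoate | CC(C)=CCc1c(OC(=O)c2c(C)cc(O[Si](C)(C)C(C)(C)C)cc2O[Si](C)(C)C(C)(C)C)cc(CO[Si](c2ccccc2)(c2ccccc2)C(C)(C)C)cc1O
F3 | step 9 | 2,4-dihydroxy-6-(hydroxymethyl)-3-(3-methylbut-2-en-1-yl)benzaldehyde | CC(C)=CCc1c(O)cc(CO)c(C=O)c1O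
F4 | step 9 | 4-formyl-3-hydroxy-5-(hydroxymethyl)-2-(3-methylbut-2-en-1-yl)phenyl 2,4-bis[(tert-butyldimethylsilyl)oxy]-6-methylbenzoate | CC(C)=CCc1c(OC(=O)c2c(C)cc(O[Si](C)(C)C(C)(C)C)cc2O[Si](C)(C)C(C)(C)C)cc(CO)c(C=O)c1O
F5 | step 9 | 3-hydroxy-4,5-bis(hydroxymethyl)-2-(3-methylbut-2-en-1-yl)phenyl 2,4-bis[(tert-butyldimethylsilyl)oxy]-6-methylbenzoate | CC(C)=CCc1c(OC(=O)c2c(C)cc(O[Si](C)(C)C(C)(C)C)cc2O[Si](C)(C)C(C)(C)C)cc(CO)c(CO)c1O
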